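Germacrane numbering is used throughout: C1–C10 form the ring, C11 (with C12 and C13) sits on C7, C14 is the methyl on C10 and C15 the hydroxymethyl on C4.

## The problem

The target 40 is a germacranolide: a ten-membered carbocycle with an E-C9=C10 and a Z-C4=C5 trisubstituted olefin, and an α-methylene-γ-butyrolactone (C12 carbonyl to O6) trans-fused across C6–C7. It has five stereocentres: C1 (free allylic alcohol), C3 (allylic acetate) and the contiguous triad C6/C7/C8 (lactone oxygen, C11 branch, angelate). Within the triad one centre can set the next: C6 and C7 can come from one aldol, and C8 from reduction of a ketone next to C7. C3 is cut off from the triad by the sp2 carbons C4 and C5, so it needs its own enantioselective step, and C1 can only be set when the ring is closed or afterwards. The α-methylene lactone is a Michael acceptor, the angelate isomerises to the tiglate and is an allylic ester, the C3 acetate would be eliminated if C1 were a carbonyl while it is in place, and two allylic alcohols must stay unoxidised. Lactone and acetate therefore belong late, and the last unmasking must be non-basic. Closing a ten-membered ring is costly, and the Z geometry of C4=C5 cannot be left to thermodynamics. The enabling feature is that the Z olefin holds C3 and C6 cis, so O3 and O6 can be bound to one silicon in a seven-membered ring (O3, C3, C4, C5, C6, O6, Si) that tolerates only a cis olefin. Making C4=C5 inside that ring fixes the geometry and joins two halves of the molecule in the same operation.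

## Retrosynthesis

**Lactone, acetate and silyl groups last (40 ← 39 ← 38 ← 35).** The O1 and O15 silyl ethers of 39 are removed last, the C3 acetate of 39 comes from alcohol 38, and the lactone of 38 is cut at O6–C12 with C12 lowered to the alcohol, giving triol 35. Carrying C12 as a silyl ether instead of an acrylate keeps a Michael acceptor and a premature lactonisation out of the ring-forming steps. In 35 the primary C12 hydroxyl differs from the secondary C3 and C6 hydroxyls by rate of oxidation, so the forward step must oxidise only the primary allylic alcohol and let O6 close the lactol.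

**Ten-membered ring at C1–C10 (35 ← 34 ← 33 ← 32).** Triol 35 comes from silaketal 34 by fluoride, 34 from alcohol 33 by silylation, and 33 from iodoalkene aldehyde 32 by cutting C1–C10. This bond is the retron of an alkenylchromium addition, which tolerates the esters. A cut at C7–C8 would have to set two centres in the macrocyclisation, and a cut at C2–C3 would be an aldol prone to elimination. Closing the ring while the silaketal is still on keeps O3 as a silyl ether, so the C1 aldehyde is not β to an acetate, and it removes rotational freedom. The forward reaction must close the ring at high dilution and deliver the 1S alcohol.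

**C8–C10 built after the metathesis (32 ← 31 ← 30 ← 27 ← 25 ← 24 ← 22 + 23, 28).** Aldehyde 32 comes from PMB ether 30 through alcohol 31. The angelate of 30 is cut to alcohol 27 and angelic acid 28, the iodoalkene of 27 to alkyne 25, the C8 carbinol to ynone 24, and C8–C9 to Weinreb amide 22 and propynylmagnesium bromide 23. Placing these cuts after the metathesis is deliberate. An alkyne or iodoalkene five atoms from the C5 vinyl group would offer the catalyst a five-membered closure, and a terminal vinyl group would not survive Cp2Zr(H)Cl. After the metathesis only the ring olefin and the 1,1-disubstituted C11=C13 remain. The forward steps need a catalyst-controlled ketone reduction and a regioselective syn-hydrozirconation.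

**Key disconnection: C4=C5 (22 ← 21).** The ring olefin of 22 is cut to the vinyl group and the methylene of acyclic silaketal 21. Wittig-type constructions offer no control of a trisubstituted Z allylic diol of this kind, whereas here the ring size dictates the geometry. The precursor is two independent allylic alcohols on one silicon, and the forward reaction needs only chemoselectivity among three olefins.

**Silaketal (21 ← 9 + 18 + 19).** Both Si–O bonds are cut, giving fragment 1 alcohol 9, fragment 2 alcohol 18 and dichlorodiisopropylsilane 19. Stepwise silylation through a monochlorosilane avoids symmetrical products. Each fragment then carries exactly one free hydroxyl.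

**Fragment 2 (18 ← 17 ← 16 ← 15 ← 12 + 13; 12 ← 10 + 11).** The O12 silyl ether of 18 comes from diol 17, whose C12 oxygen is removed to the isopropenyl group of Weinreb amide 16. Amide 16 comes from imide 15, and C6–C7 is cut to acrolein 13 and the dienolate of senecioyl imide 12, made from auxiliary 10 and acid chloride 11. A syn aldol on the C6 side is preferred to an anti aldol on the C8 side because it is the better-precedented reaction and brings in the vinyl group directly. The forward sequence needs α-selective reaction of the dienolate and an allylic oxidation that touches only the isopropenyl methyl.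

**Fragment 1 (9 ← 8 ← 4 + 6; 4 ← 3 ← 1 + 2; 6 ← 5).** The C3 carbinol of 9 is cut at C–H to enone 8, which is cut at C3–C4 to Weinreb amide 4 and bromide 6 (reacting as alkenyllithium 7). Amide 4 comes from ester 3, made from alcohol 1 and acrylate 2, and 6 from bromoallyl alcohol 5. A hydroxy acid from the chiral pool would need its carboxyl turned into the 2-substituted allyl unit over several steps, while the enone reduction sets C3 in one step.

## Roads not taken

**Alternative 1:** The cut is the C6–O bond of the lactone. In the forward key step Pd(PPh3)4 (zerovalent palladium) would ionise the allylic C4–O bond of the vinyl spiro-epoxide acid A2 to a π-allyl complex over C4–C6, and the C12 carboxylate would add at C6 to give the lactone A1.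
- Merits: one step makes the lactone, moves the olefin to C4=C5 and frees the C15 hydroxyl. A1 is only an acetylation and a desilylation away from 40, and C12 never needs a late oxidation. In end-game economy this road is better than the chosen one.
- Weak points: every hard problem has to be solved before the key step. A2 already needs the ten-membered ring, a C5=C6 olefin and a quaternary epoxide carbon of defined configuration. Nothing enforces the Z geometry, since the π-allyl unit can equilibrate. The C8 angelate is itself an allylic ester open to ionisation by zerovalent palladium, and attack at C4 or β-hydride elimination compete.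
- Comparison: the chosen plan sets against the shorter finish a geometry fixed by ring size and a key step that also couples the fragments.

**Alternative 2:** The cuts are C1–C2 and O–C3. The nitrile oxide generated from enal oxime A4 would add to its terminal C2=C3 vinyl group, closing the isoxazoline and the ten-membered ring together to give A3.
- Merits: ring closure, a C–C bond and the C3 oxygen arrive in one metal-free step that tolerates the lactone. The isoxazoline stores the C1/C3 oxygen pattern as a masked aldol. As a macrocyclisation it is at least as attractive as a chromium-mediated closure.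
- Weak points: C3 would be set by the facial preference of a macrocyclic transition state with no controlling element. The vinyl group is part of a 1,3-diene with C4=C5, so site selectivity is open. The conjugated nitrile oxide can dimerise at the dilution needed. A4 must already contain the Z-C4=C5 olefin, so the central problem is not solved. A3 still lacks the C13 methylene and carries a PMB ether at O8, so N–O cleavage, C1 reduction with another uncontrolled centre, methylenation, angeloylation and acetylation remain.
- Comparison: the chosen plan sets against the elegant closure a C3 centre fixed by a reagent-controlled reduction and a shorter finish.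

**Alternative 3:** The cut is C7–C8. The 13-membered diallylic ether A6, lithiated at C8, would undergo a [2,3]-Wittig shift that forms C7–C8, breaks C13–O and gives the ten-membered C8 carbinol A5 with the C11=C13 methylene.
- Merits: a large ether ring is easier to close than the carbocycle. The contraction creates the ring bond, two stereocentres and the exocyclic methylene at once, and O8 emerges free for the angelate. In bond and stereocentre economy it beats a metathesis that creates no stereocentre.
- Weak points: deprotonation can occur at C8 or C13. The C8 anion is vinylogously β to the O1 silyl ether and can eliminate it. The configurations at C7 and C8 depend on the geometry of the C7=C11 olefin and on induction across a 13-membered ring. Both trisubstituted olefins must exist beforehand. The strong base meets five silyl ethers.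
- Comparison: the chosen plan sets against the higher economy C6/C7 from an auxiliary-controlled aldol and C8 from a catalyst-controlled reduction, all under mild conditions.

Key step: step 12

Remark on the chemistry: the senses of the two CBS reductions are assigned by the usual model, with the alkenyl group (step 5) and the branched C7 carbon (step 14) taken as the larger ketone substituent.

## Route

Step 1
Reactants: 1 4-methoxybenzyl alcohol; 2 methyl acrylate
Product: 3 methyl 3-[(4-methoxybenzyl)oxy]propanoate
Conditions: NaH (5 mol %), excess 2, THF, 0 °C to rt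
Reagents that add atoms: none
Why: Base-catalysed oxa-Michael addition of the benzylic alkoxide to the acrylate; catalytic alkoxide and excess acrylate keep transesterification small.

Step 2
Reactants: 3 methyl 3-[(4-methoxybenzyl)oxy]propanoate
Product: 4 N-methoxy-3-[(4-methoxybenzyl)oxy]-N-methylpropanamide
Conditions: MeNH(OMe)·HCl, i-PrMgCl, THF, −20 °C
Reagents that add atoms: N,O-dimethylhydroxylamine hydrochloride, CNOC.Cl
Why: Weinreb amide formation by aminolysis of the ester with the magnesium amide; the low temperature avoids β-elimination of the PMB ether.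

Step 3
Reactants: 5 2-bromoprop-2-en-1-ol
Product: 6 [(2-bromoprop-2-en-1-yl)oxy](tert-butyl)diphenylsilane
Conditions: TBDPSCl, imidazole, CH2Cl2, 0 °C to rt
Reagents that add atoms: tert-butyl(chloro)diphenylsilane, CC(C)(C)[Si](Cl)(c1ccccc1)c1ccccc1
Why: Imidazole-mediated silylation of the primary allylic alcohol; TBDPS is chosen to outlast every later fluoride or acid treatment except the last.

Step 4
Reactants: 6 [(2-bromoprop-2-en-1-yl)oxy](tert-butyl)diphenylsilane; 4 N-methoxy-3-[(4-methoxybenzyl)oxy]-N-methylpropanamide
Product: 8 2-{[(tert-butyldiphenylsilyl)oxy]methyl}-5-[(4-methoxybenzyl)oxy]pent-1-en-3-one, via 2-lithioallyl silyl ether 7 (not isolated)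
Conditions: t-BuLi (2 equiv), Et2O, −78 °C; then 4, −78 to −40 °C; cold aq NH4Cl (inverse quench)
Reagents that add atoms: none
Why: Bromine–lithium exchange gives the alkenyllithium, which adds once to the Weinreb amide through the chelated tetrahedral intermediate (Weinreb ketone synthesis); the cold inverse quench keeps the liberated amine from adding to the enone.

Step 5
Reactants: 8 2-{[(tert-butyldiphenylsilyl)oxy]methyl}-5-[(4-methoxybenzyl)oxy]pent-1-en-3-one
Product: 9 (3S)-2-{[(tert-butyldiphenylsilyl)oxy]methyl}-5-[(4-methoxybenzyl)oxy]pent-1-en-3-ol (fragment 1)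
Conditions: (R)-2-methyl-CBS-oxazaborolidine (20 mol %), catecholborane, toluene, −78 °C
Reagents that add atoms: none
Why: Corey–Bakshi–Shibata reduction; the α-branched alkenyl group acts as the large substituent, so the (R)-catalyst should deliver hydride to give the 3S carbinol, which sets C3.

Step 6
Reactants: 10 (S)-4-benzyloxazolidin-2-one; 11 3-methylbut-2-enoyl chloride
Product: 12 (S)-4-benzyl-3-(3-methylbut-2-enoyl)oxazolidin-2-one
Conditions: n-BuLi, THF, −78 °C; then 11, −78 to 0 °C
Reagents that add atoms: none
Why: N-acylation of the lithiated oxazolidinone with the acid chloride.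

Step 7
Reactants: 12 (S)-4-benzyl-3-(3-methylbut-2-enoyl)oxazolidin-2-one; 13 acrolein
Product: 15 (S)-4-benzyl-3-[(2S,3R)-3-hydroxy-2-(prop-1-en-2-yl)pent-4-enoyl]oxazolidin-2-one, via boron dienolate 14 (not isolated)
Conditions: n-Bu2BOTf, Et3N, CH2Cl2, −78 to 0 °C; 13, −78 °C; then pH 7 buffer, MeOH, H2O2, 0 °C
Reagents that add atoms: none
Why: Evans boron aldol through the γ-deprotonated Z-dienolate, which reacts at Cα in a Zimmerman–Traxler chair on the face away from the benzyl group; this sets C6 (R) and C7 (S) in the syn relationship and leaves the isopropenyl group out of conjugation.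

Step 8
Reactants: 15 (S)-4-benzyl-3-[(2S,3R)-3-hydroxy-2-(prop-1-en-2-yl)pent-4-enoyl]oxazolidin-2-one
Product: 16 (2S,3R)-3-hydroxy-N-methoxy-N-methyl-2-(prop-1-en-2-yl)pent-4-enamide
Conditions: MeNH(OMe)·HCl, AlMe3, CH2Cl2, −20 to 0 °C
Reagents that add atoms: N,O-dimethylhydroxylamine hydrochloride, CNOC.Cl
Why: Aluminium amide transamination of the β-hydroxy imide, assisted by the aluminium alkoxide, gives the Weinreb amide and frees the auxiliary without touching C7.

Step 9
Reactants: 16 (2S,3R)-3-hydroxy-N-methoxy-N-methyl-2-(prop-1-en-2-yl)pent-4-enamide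
Product: 17 (2S,3R)-3-hydroxy-2-(3-hydroxyprop-1-en-2-yl)-N-methoxy-N-methylpent-4-enamide
Conditions: SeO2 (0.5 equiv), t-BuOOH, CH2Cl2, 0 °C to rt, stopped at partial conversion
Reagents that add atoms: selenium dioxide, O=[Se]=O (oxygen carrier); tert-butyl hydroperoxide, CC(C)(C)OO (terminal oxygen source)
Why: Allylic oxidation with SeO2 (ene reaction, then [2,3]-shift) at the methyl of the 1,1-disubstituted olefin, the only olefin with an accessible allylic C–H besides the carbinol C–H of the vinyl group; conversion is held back to limit the enal.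

Step 10
Reactants: 17 (2S,3R)-3-hydroxy-2-(3-hydroxyprop-1-en-2-yl)-N-methoxy-N-methylpent-4-enamide
Product: 18 (2S,3R)-3-hydroxy-N-methoxy-N-methyl-2-{3-[(triethylsilyl)oxy]prop-1-en-2-yl}pent-4-enamide (fragment 2)
Conditions: TESCl (1.05 equiv), imidazole, CH2Cl2, −78 °C
Reagents that add atoms: chlorotriethylsilane, CC[Si](Cl)(CC)CC
Why: Selective silylation of the primary allylic hydroxyl over the hindered secondary C6 hydroxyl at low temperature.

Step 11
Reactants: 9 fragment 1 alcohol; 19 dichlorodiisopropylsilane; 18 fragment 2 alcohol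
Product: 21 acyclic diisopropylsilaketal joining O3 of 9 to O6 of 18 (3S 6R 7S in germacrane numbering), via chlorosilane 20 (not isolated)
Conditions: 9, excess 19, imidazole, CH2Cl2, 0 °C; evaporation of excess 19; then 18, imidazole, DMAP, DMF, rt
Reagents that add atoms: none
Why: Stepwise silaketal formation: 9 with excess dichlorosilane gives the monochlorosilane, and after the excess is removed the second alcohol displaces the remaining chloride, so 18 cannot form a symmetrical silaketal.

Step 12
Reactants: 21 acyclic diisopropylsilaketal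
Product: 22 cyclic silaketal with Z-C4=C5 in a 4,7-dihydro-1,3,2-dioxasilepine ring, carrying the C8 Weinreb amide, the C11=C13 methylene, O12-TES, O15-TBDPS and O1-PMB
Conditions: second-generation Grubbs catalyst (H2IMes)(PCy3)Cl2Ru=CHPh (10 mol %), toluene (0.005 M), 80 °C, argon sparge
Reagents that add atoms: none
Why: The ruthenium benzylidene exchanges onto the monosubstituted C5 vinyl group, the new alkylidene adds across the 1,1-disubstituted C4 methylene, and cycloreversion of the ruthenacyclobutane releases the ring olefin and a methylidene, with ethylene as the net by-product. The closest known reaction type is the temporary-silicon-tethered ring-closing metathesis of bis-allylic silaketals to trisubstituted olefins. The ring closed is the seven-membered 1,3-dioxa-2-silacyclohept-5-ene (O3, C3, C4, C5, C6, O6, Si), formed by ring-closing olefin metathesis with both olefin carbons inside the ring. No stereocentre is created; the olefin geometry is dictated by ring size, since a seven-membered ring holds only a cis double bond, which puts C3 and C6 cis and the silyloxymethyl group trans to C6. The step needs chemoselectivity among three olefins: the vinyl group is the only monosubstituted one and takes up the catalyst, the C4 methylene is the only partner that gives a common ring (the C11 methylene could only close a cyclobutene), and no alkyne, iodoalkene or angelate is present yet. High dilution suppresses cross-metathesis at the vinyl group. C2 and C7 end trans on the ring, so the bulky C7 arm can sit pseudoequatorial.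

Step 13
Reactants: 22 cyclic silaketal Weinreb amide; 23 prop-1-ynylmagnesium bromide
Product: 24 C8 ynone of the cyclic silaketal (C8 ketone, C9≡C10, C14 methyl)
Conditions: 23 (3 equiv), THF, 0 °C to rt; aq NH4Cl
Reagents that add atoms: none
Why: Weinreb ketone synthesis; the alkynyl Grignard adds once, the hindered silaketal and the silyl ethers are not attacked at 0 °C, and the weakly basic acetylide spares the C7 hydrogen.

Step 14
Reactants: 24 C8 ynone
Product: 25 (8S)-propargylic alcohol of the cyclic silaketal
Conditions: (S)-2-methyl-CBS-oxazaborolidine (1.5 equiv), catecholborane, CH2Cl2, −78 to −40 °C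
Reagents that add atoms: none
Why: Corey–Bakshi–Shibata reduction of the ynone with the branched C7 carbon as the large and the alkynyl as the small group; the (S)-catalyst should give the 8S alcohol, anti to the C11 branch, under non-basic conditions that do not epimerise C7.

Step 15
Reactants: 25 (8S)-propargylic alcohol
Product: 27 (E)-C9=C10 iodoalkene with free C8 hydroxyl, via alkenylzirconocene chloride 26 (not isolated)
Conditions: Cp2Zr(H)Cl (2.5 equiv), THF, rt; then I2, THF, 0 °C; aq Na2S2O3/NaHCO3
Reagents that add atoms: iodine, II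
Why: Hydrozirconation–iodination: syn addition of Zr–H places zirconium on the less hindered, methyl-bearing C10, and iodinolysis with retention gives the E iodoalkene with iodine trans to C8; the ring olefin and the 1,1-disubstituted C11=C13 react far more slowly than the alkyne.

Step 16
Reactants: 27 iodoalkene alcohol; 28 angelic acid
Product: 30 C8 angelate of the cyclic silaketal, via mixed anhydride 29 (not isolated)
Conditions: 28, 2,4,6-trichlorobenzoyl chloride, Et3N, toluene, rt; then 27, DMAP (0.3 equiv), toluene, rt
Reagents that add atoms: none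
Why: Yamaguchi esterification through the mixed anhydride; room temperature and little DMAP are chosen to keep the Z geometry of the angelate.

Step 17
Reactants: 30 C8 angelate
Product: 31 primary C1 alcohol of the cyclic silaketal
Conditions: DDQ, CH2Cl2/pH 7 buffer, 0 °C
Reagents that add atoms: none
Why: Oxidative cleavage of the PMB ether by DDQ (hydride abstraction, then hydrolysis of the oxocarbenium ion); silyl ethers, silaketal, angelate and iodoalkene are inert.

Step 18
Reactants: 31 primary C1 alcohol
Product: 32 C1 aldehyde of the cyclic silaketal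
Conditions: Dess–Martin periodinane, NaHCO3, CH2Cl2, 0 °C to rt
Reagents that add atoms: none
Why: Dess–Martin oxidation under buffered conditions; the β-silyloxy aldehyde does not eliminate as a β-acetoxy aldehyde would.

Step 19
Reactants: 32 C1 aldehyde
Product: 33 ten-membered carbocycle with the 3,6-O-diisopropylsilylene bridge and the free (1S)-hydroxyl
Conditions: CrCl2 (15 equiv), NiCl2 (2 mol %), DMSO–THF (0.003 M), rt
Reagents that add atoms: none
Why: Intramolecular Nozaki–Hiyama–Kishi reaction: nickel reduced in situ to its zerovalent state inserts into the C–I bond, the alkenyl group passes to trivalent chromium with retention of the E geometry and adds to the C1 aldehyde, closing the ten-membered ring. C1 is set by the bicyclic transition state, in which the pseudoaxial C2 arm is expected to expose the carbonyl face that leads to the 1S alcohol.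

Step 20
Reactants: 33 ten-membered C1 alcohol
Product: 34 O1-TBS ether of the bridged carbocycle
Conditions: TBSOTf, 2,6-lutidine, CH2Cl2, −78 to 0 °C
Reagents that add atoms: tert-butyldimethylsilyl trifluoromethanesulfonate, CC(C)(C)[Si](C)(C)OS(=O)(=O)C(F)(F)F
Why: Silylation of the hindered secondary allylic alcohol with the silyl triflate; O1 must be masked before the C3 hydroxyl is freed for acetylation.

Step 21
Reactants: 34 O1-TBS ether
Product: 35 3,6,12-triol with O1-TBS and O15-TBDPS retained
Conditions: HF·pyridine, pyridine, THF, 0 °C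
Reagents that add atoms: none
Why: Fluoride-mediated desilylation graded by the substitution at silicon: the dialkoxysilane and the primary TES ether are cleaved at 0 °C, while the secondary TBS and primary TBDPS ethers are retained.

Step 22
Reactants: 35 3,6,12-triol
Product: 38 α-methylene-γ-butyrolactone (12,6-olide) with free C3 hydroxyl, via C12 enal 36 (not isolated), via lactol 37 (not isolated)
Conditions: TEMPO (20 mol %), PhI(OAc)2, CH2Cl2, rt
Reagents that add atoms: none
Why: TEMPO/PhI(OAc)2 oxidative lactonisation: the oxoammonium salt oxidises the primary allylic alcohol much faster than the secondary ones, the C6 hydroxyl closes the lactol, and the lactol is oxidised to the lactone; the C3 hydroxyl stays.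

Step 23
Reactants: 38 lactone with free C3 hydroxyl
Product: 39 C3 acetate
Conditions: Ac2O, pyridine, DMAP (cat.), CH2Cl2, 0 °C
Reagents that add atoms: acetic anhydride, CC(=O)OC(C)=O
Why: DMAP-catalysed acetylation of the only free hydroxyl.

Step 24
Reactants: 39 C3 acetate
Product: 40 CNP0153210.6
Conditions: HF·pyridine, THF, rt, polypropylene vessel
Reagents that add atoms: none
Why: Global desilylation of O1 and O15 with acidic fluoride, which leaves the α-methylene lactone, the acetate and the angelate untouched.

## Compound list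

1 | 4-methoxybenzyl alcohol | COc1ccc(CO)cc1 | starting material
2 | methyl acrylate | C=CC(=O)OC | starting material
3 | methyl 3-[(4-methoxybenzyl)oxy]propanoate | COC(=O)CCOCc1ccc(OC)cc1 | intermediate
4 | N-methoxy-3-[(4-methoxybenzyl)oxy]-N-methylpropanamide | CON(C)C(=O)CCOCc1ccc(OC)cc1 | intermediate
5 | 2-bromoprop-2-en-1-ol | C=C(Br)CO | starting material
6 | [(2-bromoprop-2-en-1-yl)oxy](tert-butyl)diphenylsilane | C=C(Br)CO[Si](c1ccccc1)(c1ccccc1)C(C)(C)C | intermediate
7 | {3-[(tert-butyldiphenylsilyl)oxy]prop-1-en-2-yl}lithium | [Li]C(=C)CO[Si](c1ccccc1)(c1ccccc1)C(C)(C)C | intermediate (not isolated)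
8 | 2-{[(tert-butyldiphenylsilyl)oxy]methyl}-5-[(4-methoxybenzyl)oxy]pent-1-en-3-one | C=C(CO[Si](c1ccccc1)(c1ccccc1)C(C)(C)C)C(=O)CCOCc1ccc(OC)cc1 | intermediate
9 | (3S)-2-{[(tert-butyldiphenylsilyl)oxy]methyl}-5-[(4-methoxybenzyl)oxy]pent-1-en-3-ol (fragment 1: C1–C4 and C15) | O[C@@H](CCOCc1ccc(OC)cc1)C(=C)CO[Si](c1ccccc1)(c1ccccc1)C(C)(C)C | intermediate
10 | (S)-4-benzyloxazolidin-2-one | O=C1N[C@@H](Cc2ccccc2)CO1 | starting material
11 | 3-methylbut-2-enoyl chloride | CC(C)=CC(=O)Cl | starting material
12 | (S)-4-benzyl-3-(3-methylbut-2-enoyl)oxazolidin-2-one | CC(C)=CC(=O)N1[C@@H](Cc2ccccc2)COC1=O | intermediate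
13 | acrolein (prop-2-enal) | C=CC=O | starting material
14 | dibutylboron Z-dienolate of 12 | C=C(C)/C=C(\OB(CCCC)CCCC)N1[C@@H](Cc2ccccc2)COC1=O | intermediate (not isolated)
15 | (S)-4-benzyl-3-[(2S,3R)-3-hydroxy-2-(prop-1-en-2-yl)pent-4-enoyl]oxazolidin-2-one | C=C(C)[C@@H]([C@@H](C=C)O)C(=O)N1[C@@H](Cc2ccccc2)COC1=O | intermediate
16 | (2S,3R)-3-hydroxy-N-methoxy-N-methyl-2-(prop-1-en-2-yl)pent-4-enamide | C=C(C)[C@@H]([C@@H](C=C)O)C(=O)N(C)OC | intermediate
17 | (2S,3R)-3-hydroxy-2-(3-hydroxyprop-1-en-2-yl)-N-methoxy-N-methylpent-4-enamide | C=C(CO)[C@@H]([C@@H](C=C)O)C(=O)N(C)OC | intermediate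
18 | (2S,3R)-3-hydroxy-N-methoxy-N-methyl-2-{3-[(triethylsilyl)oxy]prop-1-en-2-yl}pent-4-enamide (fragment 2: C5–C8 and C11–C13) | C=C(CO[Si](CC)(CC)CC)[C@@H]([C@@H](C=C)O)C(=O)N(C)OC | intermediate
19 | dichlorodiisopropylsilane | CC(C)[Si](Cl)(Cl)C(C)C | starting material
20 | chlorodiisopropylsilyl ether of 9 (3S) | CC(C)[Si](Cl)(C(C)C)O[C@@H](CCOCc1ccc(OC)cc1)C(=C)CO[Si](c1ccccc1)(c1ccccc1)C(C)(C)C | intermediate (not isolated)
21 | acyclic silaketal: (2S,3R)-3-{[({(3S)-2-[(tert-butyldiphenylsilyloxy)methyl]-5-(4-methoxybenzyloxy)pent-1-en-3-yl}oxy)diisopropylsilyl]oxy}-N-methoxy-N-methyl-2-[3-(triethylsilyloxy)prop-1-en-2-yl]pent-4-enamide; germacrane centres 3S,6R,7S | C=C(CO[Si](CC)(CC)CC)[C@@H]([C@@H](C=C)O[Si](C(C)C)(C(C)C)O[C@@H](CCOCc1ccc(OC)cc1)C(=C)CO[Si](c1ccccc1)(c1ccccc1)C(C)(C)C)C(=O)N(C)OC | intermediate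
22 | cyclic silaketal: (2S)-2-{(4S,7R)-5-[(tert-butyldiphenylsilyloxy)methyl]-2,2-diisopropyl-4-[2-(4-methoxybenzyloxy)ethyl]-4,7-dihydro-1,3,2-dioxasilepin-7-yl}-N-methoxy-N-methyl-3-[(triethylsilyloxy)methyl]but-3-enamide; Z-C4=C5; germacrane centres 3S,6R,7S | C=C(CO[Si](CC)(CC)CC)[C@@H]([C@H]1C=C(CO[Si](c2ccccc2)(c2ccccc2)C(C)(C)C)[C@H](CCOCc2ccc(OC)cc2)O[Si](C(C)C)(C(C)C)O1)C(=O)N(C)OC | intermediate
23 | prop-1-ynylmagnesium bromide | CC#C[Mg]Br | starting material
24 | C8 ynone: as 22 with the amide replaced by a but-2-ynoyl ketone (C8=O, C9≡C10, C14); 3S,6R,7S | C=C(CO[Si](CC)(CC)CC)[C@@H]([C@H]1C=C(CO[Si](c2ccccc2)(c2ccccc2)C(C)(C)C)[C@H](CCOCc2ccc(OC)cc2)O[Si](C(C)C)(C(C)C)O1)C(=O)C#CC | intermediate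
25 | propargylic alcohol: as 24 with C8 reduced to the carbinol; 3S,6R,7R,8S | C=C(CO[Si](CC)(CC)CC)[C@@H]([C@H]1C=C(CO[Si](c2ccccc2)(c2ccccc2)C(C)(C)C)[C@H](CCOCc2ccc(OC)cc2)O[Si](C(C)C)(C(C)C)O1)[C@H](O)C#CC | intermediate
26 | alkenylzirconocene chloride: as 27 with Cp2Zr(Cl) on C10 in place of iodine and on O8 in place of hydrogen | C=C(CO[Si](CC)(CC)CC)[C@@H]([C@H]1C=C(CO[Si](c2ccccc2)(c2ccccc2)C(C)(C)C)[C@H](CCOCc2ccc(OC)cc2)O[Si](C(C)C)(C(C)C)O1)[C@H](O[Zr](Cl)(C2C=CC=C2)C2C=CC=C2)/C=C(\C)[Zr](Cl)(C2C=CC=C2)C2C=CC=C2 | intermediate (not isolated)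
27 | iodoalkene alcohol: cyclic silaketal with free C8–OH and (E)-C9=C10(CH3)I, iodine trans to C8; 3S,6R,7R,8S | C=C(CO[Si](CC)(CC)CC)[C@@H]([C@H]1C=C(CO[Si](c2ccccc2)(c2ccccc2)C(C)(C)C)[C@H](CCOCc2ccc(OC)cc2)O[Si](C(C)C)(C(C)C)O1)[C@H](O)/C=C(\C)I | intermediate
28 | angelic acid, (Z)-2-methylbut-2-enoic acid | C/C=C(/C)C(=O)O | starting material
29 | angelic 2,4,6-trichlorobenzoic anhydride | C/C=C(/C)C(=O)OC(=O)c1c(Cl)cc(Cl)cc1Cl | intermediate (not isolated)
30 | C8 angelate: as 27 with O8 esterified by (Z)-2-methylbut-2-enoic acid; 3S,6R,7R,8S | C=C(CO[Si](CC)(CC)CC)[C@@H]([C@H]1C=C(CO[Si](c2ccccc2)(c2ccccc2)C(C)(C)C)[C@H](CCOCc2ccc(OC)cc2)O[Si](C(C)C)(C(C)C)O1)[C@H](OC(=O)/C(C)=C\C)/C=C(\C)I | intermediate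
31 | C1 alcohol: as 30 with the PMB ether replaced by the primary hydroxyl; 3S,6R,7R,8S | C=C(CO[Si](CC)(CC)CC)[C@@H]([C@H]1C=C(CO[Si](c2ccccc2)(c2ccccc2)C(C)(C)C)[C@H](CCO)O[Si](C(C)C)(C(C)C)O1)[C@H](OC(=O)/C(C)=C\C)/C=C(\C)I | intermediate
32 | C1 aldehyde: as 31 with C1 oxidised to the aldehyde; 3S,6R,7R,8S | C=C(CO[Si](CC)(CC)CC)[C@@H]([C@H]1C=C(CO[Si](c2ccccc2)(c2ccccc2)C(C)(C)C)[C@H](CC=O)O[Si](C(C)C)(C(C)C)O1)[C@H](OC(=O)/C(C)=C\C)/C=C(\C)I | intermediate
33 | (1S,3S,6R,7R,8R)-8-angeloyloxy-1-hydroxy-3,6-O-(diisopropylsilylene)-12-(triethylsilyloxy)-15-(tert-butyldiphenylsilyloxy)germacra-4Z,9E,11(13)-triene | C=C(CO[Si](CC)(CC)CC)[C@H]1[C@H]2C=C(CO[Si](c3ccccc3)(c3ccccc3)C(C)(C)C)[C@H](C[C@H](O)/C(C)=C/[C@H]1OC(=O)/C(C)=C\C)O[Si](C(C)C)(C(C)C)O2 | intermediate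
34 | O1-TBS ether of 33; 1S,3S,6R,7R,8R | C=C(CO[Si](CC)(CC)CC)[C@H]1[C@H]2C=C(CO[Si](c3ccccc3)(c3ccccc3)C(C)(C)C)[C@H](C[C@H](O[Si](C)(C)C(C)(C)C)/C(C)=C/[C@H]1OC(=O)/C(C)=C\C)O[Si](C(C)C)(C(C)C)O2 | intermediate
35 | (1S,3S,6R,7S,8R)-8-angeloyloxy-1-(tert-butyldimethylsilyloxy)-15-(tert-butyldiphenylsilyloxy)germacra-4Z,9E,11(13)-triene-3,6,12-triol | C=C(CO)[C@H]1[C@H](O)/C=C(/CO[Si](c2ccccc2)(c2ccccc2)C(C)(C)C)[C@@H](O)C[C@H](O[Si](C)(C)C(C)(C)C)/C(C)=C/[C@H]1OC(=O)/C(C)=C\C | intermediate
36 | C12 enal of 35 (C12 aldehyde, C3 and C6 hydroxyls free); 1S,3S,6R,7S,8R | C=C(C=O)[C@H]1[C@H](O)/C=C(/CO[Si](c2ccccc2)(c2ccccc2)C(C)(C)C)[C@@H](O)C[C@H](O[Si](C)(C)C(C)(C)C)/C(C)=C/[C@H]1OC(=O)/C(C)=C\C | intermediate (not isolated)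
37 | C12/O6 lactol of 36 (lactol carbon unassigned, other centres as in 38) | C=C1C(O)O[C@@H]2/C=C(/CO[Si](c3ccccc3)(c3ccccc3)C(C)(C)C)[C@@H](O)C[C@H](O[Si](C)(C)C(C)(C)C)/C(C)=C/[C@@H](OC(=O)/C(C)=C\C)[C@@H]12 | intermediate (not isolated)
38 | (1S,3S,6R,7R,8R)-8-angeloyloxy-3-hydroxy-1-(tert-butyldimethylsilyloxy)-15-(tert-butyldiphenylsilyloxy)germacra-4Z,9E,11(13)-trien-12,6-olide | C=C1C(=O)O[C@@H]2/C=C(/CO[Si](c3ccccc3)(c3ccccc3)C(C)(C)C)[C@@H](O)C[C@H](O[Si](C)(C)C(C)(C)C)/C(C)=C/[C@@H](OC(=O)/C(C)=C\C)[C@@H]12 | intermediate
39 | 3-O-acetate of 38; 1S,3S,6R,7R,8R | C=C1C(=O)O[C@@H]2/C=C(/CO[Si](c3ccccc3)(c3ccccc3)C(C)(C)C)[C@@H](OC(C)=O)C[C@H](O[Si](C)(C)C(C)(C)C)/C(C)=C/[C@@H](OC(=O)/C(C)=C\C)[C@@H]12 | intermediate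
40 | CNP0153210.6: (1S,3S,6R,7R,8R)-3-acetoxy-8-angeloyloxy-1,15-dihydroxygermacra-4Z,9E,11(13)-trien-12,6-olide | C=C1C(=O)O[C@@H]2/C=C(/CO)[C@@H](OC(C)=O)C[C@H](O)/C(C)=C/[C@@H](OC(=O)/C(C)=C\C)[C@@H]12 | target

## Step count and least certain steps

Total: 24 steps. Longest linear sequence: 19 steps (steps 6–10, then 11–24); the fragment 1 branch (steps 1, 2, 4, 5, then 11–24) is 18.

**Step 12 (key step).** The most likely failure is slow closure onto the hindered 1,1-disubstituted C4 olefin, which sits between two branched silyloxy carbons. The C5 alkylidene would then be diverted into cross-metathesis dimerisation or held as a six-membered chelate by the Weinreb carbonyl. The fallback is a relay that delivers the carbene onto C4; it sets out from 4 and returns at 22. But-2-yne-1,4-diol is monosilylated (TBDPSCl, imidazole) to 4-[(tert-butyldiphenylsilyl)oxy]but-2-yn-1-ol F1. Trans-hydroalumination and bromination (NaAlH2(OCH2CH2OMe)2, then N-bromosuccinimide) give (Z)-3-bromo-4-[(tert-butyldiphenylsilyl)oxy]but-2-en-1-ol F2, and O-allylation (NaH, allyl bromide) gives the relay bromide F3. Bromine–lithium exchange and addition to 4 as in step 4 give the relay enone F4, and reduction as in step 5 gives the relay alcohol F5. Tethering to 18 as in step 11 gives the relay silaketal F6. Under the conditions of step 12 the catalyst loads onto the allyl ether of F6, expels 2,5-dihydrofuran and so arrives on C4, and closure onto the C5 vinyl group gives 22.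

**Step 19.** The most likely failure is poor facial selectivity at C1, because nothing but the conformation of the forming bridged bicycle distinguishes the two faces of the aldehyde. Slow closure of the strained bicycle is the second concern. The fallback sets out from 32 and returns at 33. The cyclisation product, including the C1 epimer (1R)-alcohol F7, is oxidised with Dess–Martin periodinane to the C1 enone F8. Reduction with (R)-2-methyl-CBS-oxazaborolidine and catecholborane, with the alkenyl C10 as the large group, gives 33, so that C1 is set by the reagent and not by the ring closure.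

**Step 9.** The most likely failure is over-oxidation to the C12 enal, which the free C6 hydroxyl can trap as a lactol that is oxidised further; the new C12 alcohol can also lactonise onto the amide. The fallback sets out from 16 and returns at 18. The C6 hydroxyl is capped first as the 4-methoxybenzyl ether F9 (4-methoxybenzyl trichloroacetimidate, camphorsulfonic acid cat.). Allylic oxidation as in step 9 then gives the C12 alcohol F10, silylation as in step 10 gives the TES ether F11, and DDQ returns 18.

**Step 15.** The most likely failure is regiochemical leakage (zirconium on C9) and hydrozirconation of the C11=C13 methylene by the excess reagent. The fallback sets out from 25 and returns at 27. Syn-hydrosilylation catalysed by PtCl2 and XPhos with Et3SiH places silicon distal to the carbinol and gives the (E)-alkenylsilane F12. Iododesilylation with N-iodosuccinimide in (CF3)2CHOH at 0 °C gives 27 with retention.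

**Step 16.** The most likely failure is Z-to-E isomerisation of the activated angelate to the tiglate, together with sluggish acylation of the hindered C8 hydroxyl. The fallback sets out from 27 and returns at 30. Acylation with 2-[bis(2,2,2-trifluoroethoxy)phosphoryl]propanoic acid (DCC, DMAP) gives the phosphonopropionate F13. Still–Gennari olefination with acetaldehyde (KN(SiMe3)2, 18-crown-6, THF, −78 °C) then builds the Z-2-methylbut-2-enoate on the substrate and gives 30.

## Further compounds

F1 | step 12 | 4-[(tert-butyldiphenylsilyl)oxy]but-2-yn-1-ol | OCC#CCO[Si](c1ccccc1)(c1ccccc1)C(C)(C)C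
F2 | step 12 | (Z)-3-bromo-4-[(tert-butyldiphenylsilyl)oxy]but-2-en-1-ol | OC/C=C(\Br)CO[Si](c1ccccc1)(c1ccccc1)C(C)(C)C
F3 | step 12 | relay bromide, (Z)-allyl 3-bromo-4-[(tert-butyldiphenylsilyl)oxy]but-2-enyl ether | C=CCOC/C=C(\Br)CO[Si](c1ccccc1)(c1ccccc1)C(C)(C)C
F4 | step 12 | relay enone, 8 with a CH2O-allyl group on the olefin terminus | C=CCOC/C=C(\C(=O)CCOCc1ccc(OC)cc1)CO[Si](c1ccccc1)(c1ccccc1)C(C)(C)C
F5 | step 12 | relay alcohol, (3S)-carbinol from F4 | C=CCOC/C=C(\[C@@H](O)CCOCc1ccc(OC)cc1)CO[Si](c1ccccc1)(c1ccccc1)C(C)(C)C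
F6 | step 12 | relay silaketal, 21 with a CH2O-allyl group on the C4 olefin terminus | C=C(CO[Si](CC)(CC)CC)[C@@H]([C@@H](C=C)O[Si](C(C)C)(C(C)C)O[C@@H](CCOCc1ccc(OC)cc1)/C(CO[Si](c1ccccc1)(c1ccccc1)C(C)(C)C)=C\COCC=C)C(=O)N(C)OC
F7 | step 19 | C1 epimer of 33, (1R)-alcohol | C=C(CO[Si](CC)(CC)CC)[C@H]1[C@H]2C=C(CO[Si](c3ccccc3)(c3ccccc3)C(C)(C)C)[C@H](C[C@@H](O)/C(C)=C/[C@H]1OC(=O)/C(C)=C\C)O[Si](C(C)C)(C(C)C)O2
F8 | step 19 | C1 enone of the bridged carbocycle | C=C(CO[Si](CC)(CC)CC)[C@H]1[C@H]2C=C(CO[Si](c3ccccc3)(c3ccccc3)C(C)(C)C)[C@H](CC(=O)/C(C)=C/[C@H]1OC(=O)/C(C)=C\C)O[Si](C(C)C)(C(C)C)O2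
F9 | step 9 | O6-(4-methoxybenzyl) ether of 16 | C=C(C)[C@@H]([C@@H](C=C)OCc1ccc(OC)cc1)C(=O)N(C)OC
F10 | step 9 | C12 alcohol from F9 | C=C(CO)[C@@H]([C@@H](C=C)OCc1ccc(OC)cc1)C(=O)N(C)OC
F11 | step 9 | O12-triethylsilyl ether of F10 | C=C(CO[Si](CC)(CC)CC)[C@@H]([C@@H](C=C)OCc1ccc(OC)cc1)C(=O)N(C)OC
F12 | step 15 | (E)-C10 triethylsilyl alkene, 27 with SiEt3 in place of iodine | C=C(CO[Si](CC)(CC)CC)[C@@H]([C@H]1C=C(CO[Si](c2ccccc2)(c2ccccc2)C(C)(C)C)[C@H](CCOCc2ccc(OC)cc2)O[Si](C(C)C)(C(C)C)O1)[C@H](O)/C=C(\C)[Si](CC)(CC)CC
F13 | step 16 | O8 2-[bis(2,2,2-trifluoroethoxy)phosphoryl]propanoate of 27 | C=C(CO[Si](CC)(CC)CC)[C@@H]([C@H]1C=C(CO[Si](c2ccccc2)(c2ccccc2)C(C)(C)C)[C@H](CCOCc2ccc(OC)cc2)O[Si](C(C)C)(C(C)C)O1)[C@H](OC(=O)C(C)P(=O)(OCC(F)(F)F)OCC(F)(F)F)/C=C(\C)I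
A1 | alternative 1 | lactone from the palladium step: O1-TBS, 3-deacetyl target | C=C1C(=O)O[C@@H]2/C=C(/CO)[C@@H](O)C[C@H](O[Si](C)(C)C(C)(C)C)/C(C)=C/[C@@H](OC(=O)/C(C)=C\C)[C@@H]12
A2 | alternative 1 | vinyl spiro-epoxide acid: ten-membered ring with C5=C6, C4/C15 epoxide (oxygen on the ring face later taken by O6) and free C12 acid | C=C(C(=O)O)[C@H]1/C=C/[C@@]2(CO2)[C@@H](O)C[C@H](O[Si](C)(C)C(C)(C)C)/C(C)=C/[C@H]1OC(=O)/C(C)=C\C
A3 | alternative 2 | isoxazoline-bridged ten-membered carbocycle fused to the saturated γ-lactone, O8-PMB, O15-TBS | C1C(=O)O[C@@H]2/C=C(/CO[Si](C)(C)C(C)(C)C)[C@@H]3CC(=NO3)/C(C)=C/[C@@H](OCc4ccc(OC)cc4)[C@@H]12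
A4 | alternative 2 | enal oxime with terminal C2=C3 vinyl group on the lactone-bearing chain | O/N=C/C(C)=C/[C@@H](OCc1ccc(OC)cc1)[C@H]1CC(=O)O[C@@H]1/C=C(/CO[Si](C)(C)C(C)(C)C)C=C
A5 | alternative 3 | ten-membered C8 carbinol with the C11=C13 methylene unit on C7 | C=C(CO[Si](CC)(CC)CC)[C@H]1[C@H](O[Si](CC)(CC)CC)/C=C(/CO[Si](C)(C)C(C)(C)C)[C@@H](O[Si](CC)(CC)CC)C[C@H](O[Si](C)(C)C(C)(C)C)/C(C)=C/[C@H]1O
A6 | alternative 3 | 13-membered diallylic ether with oxygen bridging C8 and C13 | O1C/C(CO[Si](CC)(CC)CC)=C/[C@H](O[Si](CC)(CC)CC)/C=C(/CO[Si](C)(C)C(C)(C)C)[C@@H](O[Si](CC)(CC)CC)C[C@H](O[Si](C)(C)C(C)(C)C)/C(C)=C/C1
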